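The flavone is cut at both bonds to C4. The pyranone carbonyl carbon comes from carbon monoxide and is joined, in one palladium-catalysed operation, to C4a, the single oxygen-free carbon of the mirror-symmetric ring A, and to C3, the methoxy-bearing α-carbon of the ring B aryl ketone. The step delivers the whole C15 skeleton as an open 2-methoxy-1,3-diketone without closing a ring; because ring A is symmetric, either ortho oxygen can later close ring C to the same flavone. The precursors are a fully substituted iodobenzene carrying three methoxymethyl ethers and two methoxy groups, and a 2-methoxyacetophenone with a methoxymethyl-protected 4-hydroxyl.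

Key step: step 8

Remark on the chemistry: all four phenols are carried as methoxymethyl ethers, so that one acid treatment at the end both unmasks them and closes ring C; CO is supplied at 1 atm from a balloon or a two-chamber vessel.

Step 1
Reactants: 1 phloroglucinol
Product: 2 1,3,5-tris(methoxymethoxy)benzene
Conditions: MOMCl (3.6 equiv), i-Pr2NEt (4.5 equiv), CH2Cl2–DMF, 0 °C → rt
Reagents that add atoms: chloromethyl methyl ether (MOMCl), COCCl
Why: Williamson-type O-alkylation (methoxymethyl protection): the hard, highly reactive chloromethyl ether should alkylate the three phenolic oxygens rather than the ring carbons, and the acetals tolerate every basic and organometallic step up to the final acid treatment.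

Step 2
Reactants: 2 1,3,5-tris(methoxymethoxy)benzene
Product: 3 2,4-dibromo-1,3,5-tris(methoxymethoxy)benzene
Conditions: NBS (2.0 equiv, portionwise), MeCN, −20 → 0 °C
Reagents that add atoms: N-bromosuccinimide (NBS), O=C1CCC(=O)N1Br
Why: Electrophilic aromatic bromination: the trialkoxybenzene reacts with NBS without acid, each bromine lowers the reactivity of the ring so that two equivalents at low temperature should stop mainly at the dibromide, and the threefold symmetry of 2 allows only one dibromide.

Step 3
Reactants: 3 2,4-dibromo-1,3,5-tris(methoxymethoxy)benzene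
Product: 4 2,4-dimethoxy-1,3,5-tris(methoxymethoxy)benzene
Conditions: NaOMe (10 equiv, 25% in MeOH), CuI (0.5 equiv), DMF, 110 °C
Reagents that add atoms: sodium methoxide, C[O-].[Na+]
Why: Ullmann-type copper-catalysed methoxylation of aryl bromides: excess methoxide with CuI in hot DMF should replace both bromines by methoxy groups, a substitution that is established for electron-rich bromides with two ortho substituents, and the acetals are inert to base.

Step 4
Reactants: 4 2,4-dimethoxy-1,3,5-tris(methoxymethoxy)benzene
Product: 6 1-iodo-3,5-dimethoxy-2,4,6-tris(methoxymethoxy)benzene, via aryllithium 5 (not isolated)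
Conditions: n-BuLi (1.2 equiv), THF, 0 °C; then I2 (1.3 equiv), −78 °C → rt; aq Na2S2O3 work-up
Reagents that add atoms: iodine, II
Why: Directed ortho-metalation followed by iodinolysis: the only ring hydrogen lies between two methoxymethoxy groups that both coordinate lithium, so deprotonation can occur only there, and iodine then gives the symmetric iodide without any acid that could harm the acetals.

Step 5
Reactants: 7 2,5-dimethoxyphenol
Product: 8 1,4-dimethoxy-2-(methoxymethoxy)benzene
Conditions: MOMCl (1.3 equiv), i-Pr2NEt (1.6 equiv), CH2Cl2, 0 °C → rt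
Reagents that add atoms: chloromethyl methyl ether (MOMCl), COCCl
Why: Methoxymethyl protection of a phenol (Williamson-type O-alkylation) masks the acidic 4'-hydroxyl for the organolithium and enolate steps and is removed in the same final acid step as the ring A acetals.

Step 6
Reactants: 8 1,4-dimethoxy-2-(methoxymethoxy)benzene
Product: 9 1-bromo-2,5-dimethoxy-4-(methoxymethoxy)benzene
Conditions: NBS (1.05 equiv), MeCN, 0 °C
Reagents that add atoms: N-bromosuccinimide (NBS), O=C1CCC(=O)N1Br
Why: Electrophilic aromatic bromination of a 1,2,4-trioxygenated benzene occurs para to the methoxymethoxy group and ortho to a methoxy group, the most activated and least hindered site, which is the carbon that becomes C1' of ring B.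

Step 7
Reactants: 9 1-bromo-2,5-dimethoxy-4-(methoxymethoxy)benzene; 10 N,2-dimethoxy-N-methylacetamide
Product: 13 1-[2,5-dimethoxy-4-(methoxymethoxy)phenyl]-2-methoxyethan-1-one, via aryllithium 11 (not isolated), via lithium hemiaminal adduct 12 (not isolated)
Conditions: n-BuLi (1.05 equiv), THF, −78 °C; then 10 (1.2 equiv), −78 → 0 °C; then AcOH, H2O
Reagents that add atoms: none
Why: Bromine–lithium exchange followed by Weinreb ketone synthesis: exchange at −78 °C is faster than any ortho-lithiation, and the chelated tetrahedral adduct 12 does not collapse before the quench, so the α-methoxy ketone should form without over-addition and without the Lewis acid that a direct acylation of the arene would need.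

Step 8
Reactants: 6 1-iodo-3,5-dimethoxy-2,4,6-tris(methoxymethoxy)benzene; 13 1-[2,5-dimethoxy-4-(methoxymethoxy)phenyl]-2-methoxyethan-1-one; 14 carbon monoxide
Product: 17 1-[2,5-dimethoxy-4-(methoxymethoxy)phenyl]-3-[3,5-dimethoxy-2,4,6-tris(methoxymethoxy)phenyl]-2-methoxypropane-1,3-dione (racemic at C2, enolisable), via sodium enolate 15 (not isolated), via sodium diketonate 16 (not isolated)
Conditions: 13 (2.0 equiv), NaN(SiMe3)2 (2.0 equiv), THF, 0 °C; then 6 (1.0 equiv), Pd(dba)2 (5 mol%), Ph2P(CH2)3PPh2 (6 mol%), CO (14, 1 atm), THF–dioxane, 80 °C; then AcOH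
Reagents that add atoms: none
Why: The C–I bond of 6 adds oxidatively to zerovalent palladium, CO inserts to give an aroyl complex of divalent palladium, enolate 15 displaces iodide and C–C reductive elimination completes the C4a–C4 and C4–C3 bonds, after which the more acidic product is deprotonated by the second equivalent of 15 and rests as diketonate 16 until the acetic acid quench. The closest known reaction is the palladium-catalysed carbonylative α-arylation of aryl ketones with aryl iodides to 1,3-diketones, applied here to a more crowded iodide and an α-alkoxy ketone. No ring is closed, and the C2 centre of 17 is formed racemic without control, which is harmless because it is enolisable and becomes the sp2 carbon C3 of the flavone. The step needs carbonylative coupling to outrun direct α-arylation, O-acylation of the enolate and hydrodeiodination. The two ortho methoxymethoxy groups of 6 slow reductive elimination from the crowded arylpalladium and favour CO insertion, which moves the metal one atom away from the ring, while the chelating diphosphine under CO stabilises the aroyl complex. Ketone 13 has a single enolisable carbon and iodide 6 is symmetric about its C–I axis, so only one diketone can form, and the stability of 16 should drive the coupling and block a second acylation.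

Step 9
Reactants: 17 1-[2,5-dimethoxy-4-(methoxymethoxy)phenyl]-3-[3,5-dimethoxy-2,4,6-tris(methoxymethoxy)phenyl]-2-methoxypropane-1,3-dione
Product: 19 5,7-dihydroxy-2-(4-hydroxy-2,5-dimethoxyphenyl)-3,6,8-trimethoxy-4H-chromen-4-one (5,7,4'-trihydroxy-3,6,8,2',5'-pentamethoxyflavone), via tetrahydroxy diketone 18 (not isolated)
Conditions: 3 M HCl, MeOH, 60 °C
Reagents that add atoms: none
Why: Acid-catalysed acetal cleavage and cyclodehydration (the ring-closing stage of a Baker–Venkataraman flavone synthesis): methanolic HCl should remove the four methoxymethyl groups as dimethoxymethane, one of the two equivalent ortho hydroxyls of ring A adds to the ring B carbonyl in a 6-exo-trig manner and loss of water gives the aromatic pyranone, the other ortho hydroxyl becoming the hydrogen-bonded 5-OH.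

Compound list

1 | phloroglucinol (benzene-1,3,5-triol) | Oc1cc(O)cc(O)c1 | starting material
2 | 1,3,5-tris(methoxymethoxy)benzene | COCOc1cc(OCOC)cc(OCOC)c1 | intermediate
3 | 2,4-dibromo-1,3,5-tris(methoxymethoxy)benzene | COCOc1cc(OCOC)c(Br)c(OCOC)c1Br | intermediate
4 | 2,4-dimethoxy-1,3,5-tris(methoxymethoxy)benzene | COCOc1cc(OCOC)c(OC)c(OCOC)c1OC | intermediate
5 | [3,5-dimethoxy-2,4,6-tris(methoxymethoxy)phenyl]lithium | [Li]c1c(OCOC)c(OC)c(OCOC)c(OC)c1OCOC | intermediate
6 | 1-iodo-3,5-dimethoxy-2,4,6-tris(methoxymethoxy)benzene | COc1c(OCOC)c(I)c(OCOC)c(OC)c1OCOC | intermediate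
7 | 2,5-dimethoxyphenol | COc1ccc(OC)c(O)c1 | starting material
8 | 1,4-dimethoxy-2-(methoxymethoxy)benzene | COCOc1cc(OC)ccc1OC | intermediate
9 | 1-bromo-2,5-dimethoxy-4-(methoxymethoxy)benzene | COCOc1cc(OC)c(Br)cc1OC | intermediate
10 | N,2-dimethoxy-N-methylacetamide | COCC(=O)N(C)OC | starting material
11 | [2,5-dimethoxy-4-(methoxymethoxy)phenyl]lithium | [Li]c1cc(OC)c(OCOC)cc1OC | intermediate
12 | lithium 1-[2,5-dimethoxy-4-(methoxymethoxy)phenyl]-2-methoxy-1-[methoxy(methyl)amino]ethan-1-olate (tetrahedral adduct, racemic) | COCC([O-])(N(C)OC)c1cc(OC)c(OCOC)cc1OC.[Li+] | intermediate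
13 | 1-[2,5-dimethoxy-4-(methoxymethoxy)phenyl]-2-methoxyethan-1-one | COCC(=O)c1cc(OC)c(OCOC)cc1OC | intermediate
14 | carbon monoxide | [C-]#[O+] | starting material
15 | sodium (Z)-1-[2,5-dimethoxy-4-(methoxymethoxy)phenyl]-2-methoxyethen-1-olate | CO/C=C(\[O-])c1cc(OC)c(OCOC)cc1OC.[Na+] | intermediate
16 | sodium 1,3-diketonate of 17 (delocalised anion, drawn as one enolate form without fixed double-bond geometry) | COC(C(=O)c1c(OCOC)c(OC)c(OCOC)c(OC)c1OCOC)=C([O-])c1cc(OC)c(OCOC)cc1OC.[Na+] | intermediate
17 | 1-[2,5-dimethoxy-4-(methoxymethoxy)phenyl]-3-[3,5-dimethoxy-2,4,6-tris(methoxymethoxy)phenyl]-2-methoxypropane-1,3-dione (racemic at C2, enolisable) | COC(C(=O)c1c(OCOC)c(OC)c(OCOC)c(OC)c1OCOC)C(=O)c1cc(OC)c(OCOC)cc1OC | intermediate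
18 | 1-(4-hydroxy-2,5-dimethoxyphenyl)-2-methoxy-3-(2,4,6-trihydroxy-3,5-dimethoxyphenyl)propane-1,3-dione (racemic at C2, enolisable) | COC(C(=O)c1c(O)c(OC)c(O)c(OC)c1O)C(=O)c1cc(OC)c(O)cc1OC | intermediate
19 | 5,7-dihydroxy-2-(4-hydroxy-2,5-dimethoxyphenyl)-3,6,8-trimethoxy-4H-chromen-4-one (no stereocentre) | COc1cc(-c2oc3c(OC)c(O)c(OC)c(O)c3c(=O)c2OC)c(OC)cc1O | target

Total step count: 9. Longest linear sequence: 6 (steps 1, 2, 3, 4, 8, 9); the ring B branch (steps 5, 6, 7) joins at step 8.

Steps most likely to fail

Step 8. Oxidative addition at the fully substituted ring may be slow, so that hydrodeiodination takes over, or the aroyl complex may be intercepted at the enolate oxygen instead of at carbon. The fallback makes the two bonds to C4 one after the other by polar chemistry; it sets out from 4 and 13 and comes back at 17. Compound 4 is lithiated as in step 4 to aryllithium 5, which is treated with DMF at −78 °C to give the lithium (dimethylamino)[3,5-dimethoxy-2,4,6-tris(methoxymethoxy)phenyl]methanolate F1, and the AcOH quench should release 3,5-dimethoxy-2,4,6-tris(methoxymethoxy)benzaldehyde F2. Aldol addition of enolate 15 (from 13 and NaN(SiMe3)2, THF, −78 °C) to F2, followed by an AcOH quench, should give 3-hydroxy-1-[2,5-dimethoxy-4-(methoxymethoxy)phenyl]-3-[3,5-dimethoxy-2,4,6-tris(methoxymethoxy)phenyl]-2-methoxypropan-1-one F3 as a mixture of diastereomers. Oxidation with Dess–Martin periodinane (CH2Cl2, NaHCO3, rt) converges both diastereomers on 17.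

Step 3. Reductive loss of bromine may compete with C–O coupling at the two crowded positions, or the reaction may stall after the first substitution. The fallback separates C–O bond formation from methylation; it sets out from 3 and comes back at 4. Palladium-catalysed hydroxylation of both C–Br bonds (KOH, Pd2(dba)3, t-BuXPhos, dioxane–H2O, 100 °C, then neutralisation with NaH2PO4) should give 2,4,6-tris(methoxymethoxy)benzene-1,3-diol F4. Williamson methylation (MeI, K2CO3, acetone, reflux) then gives 4.

Step 2. The degree of bromination may not be controllable, giving a mixture of mono-, di- and tribromide that is hard to separate. The fallback replaces stoichiometric control by exhaustive bromination and removal of one bromine; it sets out from 2 and comes back at 3. Excess NBS (3.3 equiv, MeCN, rt) should give 1,3,5-tribromo-2,4,6-tris(methoxymethoxy)benzene F5. A single bromine–lithium exchange (n-BuLi, 1.0 equiv, THF, −78 °C) gives [3,5-dibromo-2,4,6-tris(methoxymethoxy)phenyl]lithium F6, which is protonated with MeOH at −78 °C to return 3.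

Further compounds

F1 | step 8 | lithium (dimethylamino)[3,5-dimethoxy-2,4,6-tris(methoxymethoxy)phenyl]methanolate (racemic, not isolated) | COc1c(OCOC)c(C([O-])N(C)C)c(OCOC)c(OC)c1OCOC.[Li+]
F2 | step 8 | 3,5-dimethoxy-2,4,6-tris(methoxymethoxy)benzaldehyde | COc1c(OCOC)c(C=O)c(OCOC)c(OC)c1OCOC
F3 | step 8 | 3-hydroxy-1-[2,5-dimethoxy-4-(methoxymethoxy)phenyl]-3-[3,5-dimethoxy-2,4,6-tris(methoxymethoxy)phenyl]-2-methoxypropan-1-one (racemic, mixture of syn and anti diastereomers) | COC(C(O)c1c(OCOC)c(OC)c(OCOC)c(OC)c1OCOC)C(=O)c1cc(OC)c(OCOC)cc1OC
F4 | step 3 | 2,4,6-tris(methoxymethoxy)benzene-1,3-diol | COCOc1cc(OCOC)c(O)c(OCOC)c1O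
F5 | step 2 | 1,3,5-tribromo-2,4,6-tris(methoxymethoxy)benzene | COCOc1c(Br)c(OCOC)c(Br)c(OCOC)c1Br
F6 | step 2 | [3,5-dibromo-2,4,6-tris(methoxymethoxy)phenyl]lithium (not isolated) | [Li]c1c(OCOC)c(Br)c(OCOC)c(Br)c1OCOC
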